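## Analysis of the target

Target 17 is [5,7-dihydroxy-2,2-dimethyl-8-(3-methylbut-2-en-1-yl)-2H-chromen-6-yl](3-hydroxyphenyl)methanone, a 2H-chromene in which benzene ring A is fused to a 2,2-dimethylpyran ring (ring C) and carries a substituent on every carbon. Going round ring A, C4a carries pyran carbon C4, C5 a hydroxyl, C6 the 3-hydroxybenzoyl group (ring B), C7 a hydroxyl, C8 the prenyl group and C8a the pyran oxygen O1. There is no stereocentre: C2 bears two methyl groups, the C3=C4 double bond is held cis by the ring, and the prenyl alkene ends in two identical methyl groups. The sensitive parts are the electron-rich C3=C4 alkene and the prenyl alkene next to the C7 hydroxyl, which acid can hydrate or cyclise to a chroman, and the oxidisable acylphloroglucinol core, which is also an ambident nucleophile. The three phenols are of two kinds, the acidic, chelated hydroxyls on C5 and C7 and the ordinary phenol on ring B. The difficulty is constitutional: ring A is a 1,3,5-trioxygenated benzene whose three C–H positions start out equivalent and must end up carrying three different carbon substituents in a fixed order. The strategy rests on the fact that C4 is bonded to C4a, which lies between the oxygens on C5 and C8a, and that these two oxygens are mirror images of each other in 2,4,6-trihydroxybenzaldehyde 1, so the formyl carbon can become C4 and either ortho oxygen can become O1 with the same result. Once the pyran ring is closed, the two remaining ring carbons differ, since C6 sits between two phenolic oxygens and C8 between one phenolic oxygen and O1.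

## Retrosynthetic reasoning

**17 ⇒ 16 (O–Si bond on ring B).** The last disconnection is the silyl ether on the ring B oxygen. Only the ring A anion should meet the prenyl electrophile 15, so the ring B phenol is kept masked during the alkylation. A triisopropylsilyl ether survives aryllithium, dilute acid and amidine base, and falls to fluoride. The final unveiling therefore needs no acid, which the prenyl group next to the C7 hydroxyl would not tolerate.

**16 ⇒ 14 + 15 (C8–CH2 bond).** C8 is the only unsubstituted carbon of ring A in 14. It is ortho to the C7 oxygen and para to the C5 oxygen, so the delocalised anion of 14 can be C-alkylated productively only there. The prenyl group goes in late because it is the most acid-sensitive part and the preceding acetal cleavage is acidic. The forward step has to favour carbon over oxygen alkylation.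

**14 ⇒ 13 (two O–CH2 bonds).** The C5 and C7 hydroxyls are traced back to MOM ethers. These are needed earlier as directing groups for metalation and as protection against the organolithium. Both lie ortho to the ketone, so mild acid should remove them while the silyl ether stays.

**13 ⇒ 7 + 10 (C6–carbonyl bond).** This cut divides the molecule into a ring A/C fragment 7 and a ring B fragment 10 of similar size, so the route is convergent. In 7, C6–H is the position flanked by two MOM ethers, where directed metalation should give aryllithium 11. The electrophile must stop at the ketone stage, which the Weinreb amide 10 ensures through the chelated adduct 12. Cutting on the ring B side of the carbonyl would instead require a hindered ring A carboxylic acid derivative and gains nothing.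

**10 ⇒ 9 ⇒ 8 (amide C–N and O–Si bonds).** The ring B fragment comes from 3-hydroxybenzoic acid 8 by amide formation to 9 and silylation.

**7 ⇒ 2 + 3 + 4 (C3–C4 and O1–C2; key disconnection).** The pyran ring is opened at both bonds. C2, C3 and the two methyl groups come from the alkenylboronic acid 3; C4 is the formyl carbon of 2; O1 is its one free ortho hydroxyl. Annulating a C–H position of a symmetric trioxygenated benzene instead would offer three equivalent sites and could repeat. The formyl carbon marks one site and can react once. Dibenzylamine 4 is taken up in allylic amine 5 and released again when 5 becomes ortho-quinone methide 6, which closes to 7.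

**2 ⇒ 1 (two O–CH2 bonds).** The MOM ethers are placed on the para oxygen and on one of the two equivalent ortho oxygens of 1 before the key step. A free para hydroxyl would make the formyl group a vinylogous acid that forms a salt with 4 and resists iminium formation. A free trihydroxybenzene nucleus would also be a carbon nucleophile towards 6. Because the same ethers are needed for the metalation, protecting first adds no step, and the mirror symmetry of 1 means either ortho oxygen gives the same compound 2.

## Alternatives that were turned down

Alternative 1: Ring A is disconnected at C5–C6 and traced back to a pyran-fused pyranone, compound A2, which is 2,2-dimethyl-7-{2-[3-(methoxymethoxy)phenyl]-2-oxoethyl}-2H,5H-pyrano[4,3-b]pyran-5-one. A2 already holds the dimethylpyran ring and all ring A carbons as a masked polyketide.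
- Forward key step: Mg(OMe)2 in methanol would open the lactone of A2 to a methyl ester and a 1,3-diketone. The methylene between the two ketones then attacks the ester carbon in a Claisen condensation that closes ring A. Enolisation gives compound A1, which is [5,7-dihydroxy-2,2-dimethyl-2H-chromen-6-yl][3-(methoxymethoxy)phenyl]methanone.
- For: the aroyl group is placed at C6 by connectivity, not by a site-selective C–H functionalisation. On this point the plan is stronger than the chosen one, which depends on metalation at C6 and not at C8.
- Against: the ester carbon to be attacked is attached to C4a of an enol ether (C4a=C8a–O1), so it is a vinylogous carbonate and a poor electrophile. The opened diketone can lose the aroyl group by retro-Claisen attack of methoxide, re-close to the pyranone, or dehydrate to a 4-pyranone. A2 itself needs a dienolate acylation at the pyranone methyl group, which consumes extra base and competes with O-acylation.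
- Comparison: A1 still needs the same C8 prenylation as 14, and its ring B MOM ether must then be removed by acid next to the prenyl group. The step count is about equal. In place of built-in C6 selectivity, the chosen route offers bond-forming steps on stable, protected intermediates (an intramolecular alkenyl transfer and an organolithium acylation), a ring A that is bought and not built, and a fallback in which the two electrophiles are introduced in the reverse order.

Alternative 2: Ring A itself is disconnected into two small fragments, compound A4, which is 3-ethoxycyclobut-2-en-1-one, and compound A5, which is the prenyl siloxyalkyne triisopropyl[(5-methylhex-4-en-1-yn-1-yl)oxy]silane.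
- Forward key step: heating opens A4 by a 4π process to a vinylketene, which adds to A5 in a [2+2] sense. A second 4π opening and a 6π closure then give compound A3, which is 5-ethoxy-2-(3-methylbut-2-en-1-yl)-3-[(triisopropylsilyl)oxy]phenol.
- For: the prenyl group is placed between two oxygens by the alkyne, so there is no late choice between carbon and oxygen alkylation. Here the plan is stronger than the chosen one. The three oxygens of A3 are also all different (free, silylated, ethylated).
- Against: it builds a benzene ring that is available with the right oxygen pattern, and it needs a multistep preparation of A5 and of A4. A3 still lacks both the pyran ring and the aroyl group. The ethyl ether on the future C5 oxygen must be cleaved at the end, and the Lewis acids or hot nucleophiles that cleave aryl ethyl ethers would attack the prenyl and chromene alkenes.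
- Comparison: the route would be clearly longer. The chosen route gives up the pre-installed prenyl group, but it uses ring A from the bottle, closes the pyran ring in one step, and ends with protecting groups that come off under conditions the target tolerates.

Alternative 3: Ring B is disconnected at C1'–C6' and C2'–C3' into compound A8, which is furan, and the ring A ynone A7, which is 1-[5,7-bis(methoxymethoxy)-2,2-dimethyl-8-(3-methylbut-2-en-1-yl)-2H-chromen-6-yl]prop-2-yn-1-one.
- Forward key step: cycloaddition of A7 and A8, thermal or with ZnI2, would give the bridged adduct A9. Adduct A9 is the 7-oxanorbornadiene [5,7-bis(methoxymethoxy)-2,2-dimethyl-8-(3-methylbut-2-en-1-yl)-2H-chromen-6-yl](7-oxabicyclo[2.2.1]hepta-2,5-dien-2-yl)methanone. Acid would then open the oxygen bridge of A9 and aromatise the new ring to give compound A6, which is [5,7-bis(methoxymethoxy)-2,2-dimethyl-8-(3-methylbut-2-en-1-yl)-2H-chromen-6-yl](3-hydroxyphenyl)methanone.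
- For: the ring B phenol appears free in A6 while the ring A oxygens are still capped, so the two kinds of phenol are told apart without an extra protecting group. This is neater than the silyl ether of the chosen route. The meta position of the hydroxyl also follows from the more stable cation when the bridge of A9 opens.
- Against: ring B is the easy part of the molecule, since 8 already contains it, and three operations replace one acylation. All the hard work on ring A (pyran ring, C6 acyl carbon, C8 prenyl group) is still needed to reach A7, by the same metalation chemistry. A8 is a reluctant diene, its adduct A9 can revert by cycloreversion, and the ynone A7 invites conjugate addition. The acid or ZnI2 needed to aromatise A9 endangers the MOM ethers, the chromene alkene and the prenyl group that A6 is supposed to retain.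
- Comparison: it is longer, and its last step would again be acidic acetal cleavage beside a prenyl group. The chosen route obtains the same differentiation for the price of one fluoride step.

Key step: step 2

Remark on the chemistry: 17 has no stereocentre and no double bond of free geometry, so the route has no stereochemical task. The transient stereocentres of 5 and 12 are formed racemic and are lost within the same step.

## Route

Step 1
Reactants: 1 2,4,6-trihydroxybenzaldehyde
Product: 2 2-hydroxy-4,6-bis(methoxymethoxy)benzaldehyde
Conditions: MOMCl (2.1 equiv), iPr2NEt, CH2Cl2, 0 °C → rt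
Reagents that add atoms: chloromethyl methyl ether (MOMCl), COCCl
Why: O-alkylation of phenols with an α-chloro ether; the para hydroxyl and one ortho hydroxyl react, while the last ortho hydroxyl is held in a hydrogen bond to the formyl oxygen and is much less nucleophilic, so about two equivalents of reagent should stop at the bis-ether. The two ortho hydroxyls of 1 are equivalent, so only one chelated bis-ether can form.

Step 2
Reactants: 2 2-hydroxy-4,6-bis(methoxymethoxy)benzaldehyde; 3 (2-methylprop-1-en-1-yl)boronic acid; 4 dibenzylamine
Product: 7 5,7-bis(methoxymethoxy)-2,2-dimethyl-2H-chromene, via allylic amine 5 (not isolated), via ortho-quinone methide 6 (not isolated)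
Conditions: 3 (1.5 equiv), 4 (1.0 equiv), 1,4-dioxane, 90 °C, N2
Reagents that add atoms: none
Why: Amine 4 condenses with the formyl group of 2 to a hemiaminal/iminium ion while boronic acid 3 binds the neighbouring phenol oxygen as a tetracoordinate boronate; the 2-methylprop-1-enyl group then migrates from boron to the iminium carbon inside this complex, which makes the C3–C4 bond and gives allylic amine 5 (borono-Mannich, Petasis reaction). At 90 °C the benzylic and allylic C–N bond of 5 ionises with loss of 4, helped by the ortho and para MOM-oxy donors, to ortho-quinone methide 6. The Z isomer of 6, in which the alkenyl group faces the carbonyl oxygen, undergoes a thermal disrotatory oxa-6π electrocyclisation that joins O1 to the CMe2 carbon C2 and closes the six-membered pyran ring with recovery of the aromatic sextet; the E isomer can reach the Z form by reversible re-addition of 4. The closest known reaction type is the amine-promoted condensation of salicylaldehydes with alkenylboronic acids to 2H-chromenes. No stereocentre is created in 7, because the carbon that is stereogenic in 5 becomes sp2 C4 and C2 carries two methyl groups. The selectivities required are the site of annulation and a single annulation; both are secured by the substrate, which has one formyl carbon and one free ortho hydroxyl, the other ortho oxygen and the para oxygen being ethers that can neither bind boron as a phenoxide nor form a quinone methide. Alkenyl transfer is intramolecular from the phenol-bound boronate, so the alkenyl group is delivered only to the iminium carbon.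

Step 3
Reactants: 8 3-hydroxybenzoic acid
Product: 9 3-hydroxy-N-methoxy-N-methylbenzamide
Conditions: MeNH(OMe)·HCl, EDC·HCl, HOBt (cat.), Et3N, CH2Cl2, 0 °C → rt
Reagents that add atoms: N,O-dimethylhydroxylamine hydrochloride, CNOC.Cl
Why: Carbodiimide-mediated amide coupling through the HOBt active ester; any aryl ester formed at the free phenol is itself an active ester and is cleaved by the same amine, so the phenol need not be protected first.

Step 4
Reactants: 9 3-hydroxy-N-methoxy-N-methylbenzamide
Product: 10 N-methoxy-N-methyl-3-[(triisopropylsilyl)oxy]benzamide
Conditions: TIPSCl, imidazole, DMF, rt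
Reagents that add atoms: chlorotriisopropylsilane (TIPSCl), CC(C)[Si](Cl)(C(C)C)C(C)C
Why: Silylation of a phenol with a silyl chloride and imidazole; the bulky aryl silyl ether is chosen because it should resist aryllithium at low temperature, dilute acid in methanol and amidine base, and is removed by fluoride.

Step 5
Reactants: 7 5,7-bis(methoxymethoxy)-2,2-dimethyl-2H-chromene; 10 N-methoxy-N-methyl-3-[(triisopropylsilyl)oxy]benzamide
Product: 13 [5,7-bis(methoxymethoxy)-2,2-dimethyl-2H-chromen-6-yl]{3-[(triisopropylsilyl)oxy]phenyl}methanone, via C6 aryllithium 11 (not isolated), via lithium hemiaminal adduct 12 (not isolated)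
Conditions: n-BuLi (1.1 equiv), THF, 0 °C; then 10, −78 °C → 0 °C; H2O
Reagents that add atoms: none
Why: Directed ortho-metalation followed by Weinreb ketone synthesis. C6–H lies between two MOM ethers whose acetal oxygens can both coordinate lithium, whereas C8–H has one MOM ether and the less basic pyran oxygen, so deprotonation should give 11; its addition to 10 gives the N,O-chelated adduct 12, which does not collapse before the quench, so the reaction stops at ketone 13.

Step 6
Reactants: 13 [5,7-bis(methoxymethoxy)-2,2-dimethyl-2H-chromen-6-yl]{3-[(triisopropylsilyl)oxy]phenyl}methanone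
Product: 14 [5,7-dihydroxy-2,2-dimethyl-2H-chromen-6-yl]{3-[(triisopropylsilyl)oxy]phenyl}methanone
Conditions: HCl (cat.), MeOH–THF, rt → 40 °C
Reagents that add atoms: none
Why: Acid-catalysed acetal exchange (methanolysis of aryl MOM ethers); both MOM groups are ortho to the ketone, which assists their loss, and the CH2 unit leaves as its dimethyl acetal. An aryl triisopropylsilyl ether is stable to dilute acid in methanol, and the C3=C4 alkene, deactivated by the conjugated aroyl group, should survive these mild conditions.

Step 7
Reactants: 14 [5,7-dihydroxy-2,2-dimethyl-2H-chromen-6-yl]{3-[(triisopropylsilyl)oxy]phenyl}methanone; 15 1-bromo-3-methylbut-2-ene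
Product: 16 [5,7-dihydroxy-2,2-dimethyl-8-(3-methylbut-2-en-1-yl)-2H-chromen-6-yl]{3-[(triisopropylsilyl)oxy]phenyl}methanone
Conditions: 15 (1.1 equiv), DBU (1.1 equiv), THF, 0 °C → rt
Reagents that add atoms: none
Why: C-alkylation of an acylphloroglucinol anion by SN2 attack on the primary allylic bromide. One equivalent of DBU deprotonates the vinylogous acid formed by the C5/C7 hydroxyls and the ketone; the delocalised anion is carbon-nucleophilic at C8, the only unsubstituted ring carbon, and the dienone formed there re-aromatises by tautomerisation, which attack at C6 or C4a cannot do. Hydrogen bonding of the oxygens to the ketone and the tight ion pair in THF disfavour O-alkylation, and the ring B oxygen is silylated.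

Step 8
Reactants: 16 [5,7-dihydroxy-2,2-dimethyl-8-(3-methylbut-2-en-1-yl)-2H-chromen-6-yl]{3-[(triisopropylsilyl)oxy]phenyl}methanone
Product: 17 [5,7-dihydroxy-2,2-dimethyl-8-(3-methylbut-2-en-1-yl)-2H-chromen-6-yl](3-hydroxyphenyl)methanone
Conditions: TBAF, AcOH, THF, 0 °C
Reagents that add atoms: none
Why: Fluoride-induced cleavage of an aryl silyl ether; acetic acid buffers the fluoride so that the acidic ring A phenols are not held as reactive anions, and neither alkene is affected.

## Compound list

1 | 2,4,6-trihydroxybenzaldehyde | O=Cc1c(O)cc(O)cc1O | starting material
2 | 2-hydroxy-4,6-bis(methoxymethoxy)benzaldehyde | O=Cc1c(O)cc(OCOC)cc1OCOC | intermediate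
3 | (2-methylprop-1-en-1-yl)boronic acid | CC(C)=CB(O)O | starting material
4 | dibenzylamine | C(NCc1ccccc1)c1ccccc1 | starting material
5 | 2-[1-(dibenzylamino)-3-methylbut-2-en-1-yl]-3,5-bis(methoxymethoxy)phenol (racemic; not isolated) | CC(C)=CC(N(Cc1ccccc1)Cc1ccccc1)c1c(O)cc(OCOC)cc1OCOC | intermediate
6 | (6Z)-3,5-bis(methoxymethoxy)-6-(3-methylbut-2-en-1-ylidene)cyclohexa-2,4-dien-1-one (not isolated) | CC(C)=C/C=C1\C(=O)C=C(OCOC)C=C1OCOC | intermediate
7 | 5,7-bis(methoxymethoxy)-2,2-dimethyl-2H-chromene | CC1(C)C=Cc2c(OCOC)cc(OCOC)cc2O1 | intermediate
8 | 3-hydroxybenzoic acid | OC(=O)c1cccc(O)c1 | starting material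
9 | 3-hydroxy-N-methoxy-N-methylbenzamide | CON(C)C(=O)c1cccc(O)c1 | intermediate
10 | N-methoxy-N-methyl-3-[(triisopropylsilyl)oxy]benzamide | CON(C)C(=O)c1cccc(O[Si](C(C)C)(C(C)C)C(C)C)c1 | intermediate
11 | [5,7-bis(methoxymethoxy)-2,2-dimethyl-2H-chromen-6-yl]lithium (not isolated) | [Li]c1c(OCOC)cc2OC(C)(C)C=Cc2c1OCOC | intermediate
12 | lithium [5,7-bis(methoxymethoxy)-2,2-dimethyl-2H-chromen-6-yl][methoxy(methyl)amino]{3-[(triisopropylsilyl)oxy]phenyl}methanolate (racemic; not isolated) | [Li]OC(N(C)OC)(c1cccc(O[Si](C(C)C)(C(C)C)C(C)C)c1)c1c(OCOC)cc2OC(C)(C)C=Cc2c1OCOC | intermediate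
13 | [5,7-bis(methoxymethoxy)-2,2-dimethyl-2H-chromen-6-yl]{3-[(triisopropylsilyl)oxy]phenyl}methanone | COCOc1cc2OC(C)(C)C=Cc2c(OCOC)c1C(=O)c1cccc(O[Si](C(C)C)(C(C)C)C(C)C)c1 | intermediate
14 | [5,7-dihydroxy-2,2-dimethyl-2H-chromen-6-yl]{3-[(triisopropylsilyl)oxy]phenyl}methanone | Oc1cc2OC(C)(C)C=Cc2c(O)c1C(=O)c1cccc(O[Si](C(C)C)(C(C)C)C(C)C)c1 | intermediate
15 | 1-bromo-3-methylbut-2-ene | CC(C)=CCBr | starting material
16 | [5,7-dihydroxy-2,2-dimethyl-8-(3-methylbut-2-en-1-yl)-2H-chromen-6-yl]{3-[(triisopropylsilyl)oxy]phenyl}methanone | CC(C)=CCc1c(O)c(C(=O)c2cccc(O[Si](C(C)C)(C(C)C)C(C)C)c2)c(O)c2c1OC(C)(C)C=C2 | intermediate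
17 | [5,7-dihydroxy-2,2-dimethyl-8-(3-methylbut-2-en-1-yl)-2H-chromen-6-yl](3-hydroxyphenyl)methanone | CC(C)=CCc1c(O)c(C(=O)c2cccc(O)c2)c(O)c2c1OC(C)(C)C=C2 | target

## Step count and least certain steps

Total step count: 8. Longest linear sequence: 6 steps (1, 2, 5, 6, 7, 8 from compound 1; equally 3, 4, 5, 6, 7, 8 from compound 8).

**Step 2 (key step).** The formyl group of 2 is flanked by two ortho oxygens and made electron-rich by ortho and para donors. Iminium formation and alkenyl transfer may therefore be slow, so that protodeboronation of 3 at 90 °C uses up the boronic acid first, or the sequence stalls at 5 without loss of the amine.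
Fallback, from 2, returning at 7: addition of (2-methylprop-1-en-1-yl)magnesium bromide (Me2C=CHMgBr, THF, 0 °C, in excess to allow for the phenol) to the formyl group should give 2-(1-hydroxy-3-methylbut-2-en-1-yl)-3,5-bis(methoxymethoxy)phenol F1. Warming F1 in toluene, or exposure to silica, should expel water to give the same ortho-quinone methide 6, which closes to 7. This replaces amine and boron mediation by a stoichiometric carbanion addition and a separate cyclodehydration.

**Step 5.** Deprotonation at C8 may compete with or overtake deprotonation at C6. C8 lies between the C7 MOM ether and O1, whose in-plane lone pair is fixed towards C8. Metalation there would place the aroyl group on the wrong carbon.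
Fallback, from 7, returning at 16: the two ring positions are the two that must be substituted, so if metalation prefers C8 the electrophiles are introduced in the reverse order. Metalation of 7 with n-BuLi and alkylation with 15 in the presence of catalytic CuBr·SMe2 should give 5,7-bis(methoxymethoxy)-2,2-dimethyl-8-(3-methylbut-2-en-1-yl)-2H-chromene F2. A second metalation of F2 can then occur only at C6, the last ring C–H, between the two MOM ethers. Addition to 10 should give [5,7-bis(methoxymethoxy)-2,2-dimethyl-8-(3-methylbut-2-en-1-yl)-2H-chromen-6-yl]{3-[(triisopropylsilyl)oxy]phenyl}methanone F3. Brief methanolysis of F3 with catalytic HCl at room temperature, kept mild because of the prenyl group, should give 16. Steps 6 and 7 are then not needed.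

**Step 7.** The anion of 14 is ambident. Alkylation at the C7 or C5 oxygen instead of C8, and a second alkylation at C8 of 16 with loss of aromaticity, are the likely losses.
Fallback, from 13, returning at 16: the C8–prenyl bond is made through an organometal instead of a phenoxide. Reduction of 13 with LiAlH4 (THF, 0 °C) should give [5,7-bis(methoxymethoxy)-2,2-dimethyl-2H-chromen-6-yl]{3-[(triisopropylsilyl)oxy]phenyl}methanol F4. With n-BuLi (2.2 equiv) the alkoxide forms first and then C8 is metalated, directed by the C7 MOM ether and O1. Alkylation with 15 in the presence of catalytic CuBr·SMe2 should give [5,7-bis(methoxymethoxy)-2,2-dimethyl-8-(3-methylbut-2-en-1-yl)-2H-chromen-6-yl]{3-[(triisopropylsilyl)oxy]phenyl}methanol F5. Oxidation of the doubly benzylic alcohol with MnO2 should give the ketone [5,7-bis(methoxymethoxy)-2,2-dimethyl-8-(3-methylbut-2-en-1-yl)-2H-chromen-6-yl]{3-[(triisopropylsilyl)oxy]phenyl}methanone F3, and mild methanolysis of its MOM ethers gives 16.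

**Step 1.** Selectivity rests only on stoichiometry and on the hydrogen bond to the formyl group, so over-alkylation to the tris-ether or incomplete alkylation may give mixtures.
Fallback, from 1, returning at 2: exhaustive alkylation with NaH and MOMCl in DMF should give 2,4,6-tris(methoxymethoxy)benzaldehyde F6. Brief treatment of F6 with dilute HCl in methanol at 0 °C to room temperature should remove one of the two equivalent MOM groups next to the formyl group. The hydrogen bond that then forms to the formyl oxygen slows loss of the second, so 2 results.

## Further compounds

F1 | step 2 | 2-(1-hydroxy-3-methylbut-2-en-1-yl)-3,5-bis(methoxymethoxy)phenol (racemic) | CC(C)=CC(O)c1c(O)cc(OCOC)cc1OCOC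
F2 | step 5 | 5,7-bis(methoxymethoxy)-2,2-dimethyl-8-(3-methylbut-2-en-1-yl)-2H-chromene | CC(C)=CCc1c(OCOC)cc(OCOC)c2C=CC(C)(C)Oc12
F3 | step 5 | [5,7-bis(methoxymethoxy)-2,2-dimethyl-8-(3-methylbut-2-en-1-yl)-2H-chromen-6-yl]{3-[(triisopropylsilyl)oxy]phenyl}methanone | CC(C)=CCc1c(OCOC)c(C(=O)c2cccc(O[Si](C(C)C)(C(C)C)C(C)C)c2)c(OCOC)c2C=CC(C)(C)Oc12
F4 | step 7 | [5,7-bis(methoxymethoxy)-2,2-dimethyl-2H-chromen-6-yl]{3-[(triisopropylsilyl)oxy]phenyl}methanol (racemic) | COCOc1cc2OC(C)(C)C=Cc2c(OCOC)c1C(O)c1cccc(O[Si](C(C)C)(C(C)C)C(C)C)c1
F5 | step 7 | [5,7-bis(methoxymethoxy)-2,2-dimethyl-8-(3-methylbut-2-en-1-yl)-2H-chromen-6-yl]{3-[(triisopropylsilyl)oxy]phenyl}methanol (racemic) | CC(C)=CCc1c(OCOC)c(C(O)c2cccc(O[Si](C(C)C)(C(C)C)C(C)C)c2)c(OCOC)c2C=CC(C)(C)Oc12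
F6 | step 1 | 2,4,6-tris(methoxymethoxy)benzaldehyde | COCOc1cc(OCOC)c(C=O)c(OCOC)c1
A1 | alternative 1 | [5,7-dihydroxy-2,2-dimethyl-2H-chromen-6-yl][3-(methoxymethoxy)phenyl]methanone | COCOc1cccc(c1)C(=O)c1c(O)cc2OC(C)(C)C=Cc2c1O
A2 | alternative 1 | 2,2-dimethyl-7-{2-[3-(methoxymethoxy)phenyl]-2-oxoethyl}-2H,5H-pyrano[4,3-b]pyran-5-one | CC1(C)C=CC2=C(O1)C=C(CC(=O)c1cccc(OCOC)c1)OC2=O
A3 | alternative 2 | 5-ethoxy-2-(3-methylbut-2-en-1-yl)-3-[(triisopropylsilyl)oxy]phenol | CCOc1cc(O)c(CC=C(C)C)c(O[Si](C(C)C)(C(C)C)C(C)C)c1
A4 | alternative 2 | 3-ethoxycyclobut-2-en-1-one | CCOC1=CC(=O)C1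
A5 | alternative 2 | triisopropyl[(5-methylhex-4-en-1-yn-1-yl)oxy]silane | CC(C)=CCC#CO[Si](C(C)C)(C(C)C)C(C)C
A6 | alternative 3 | [5,7-bis(methoxymethoxy)-2,2-dimethyl-8-(3-methylbut-2-en-1-yl)-2H-chromen-6-yl](3-hydroxyphenyl)methanone | CC(C)=CCc1c(OCOC)c(C(=O)c2cccc(O)c2)c(OCOC)c2C=CC(C)(C)Oc12
A7 | alternative 3 | 1-[5,7-bis(methoxymethoxy)-2,2-dimethyl-8-(3-methylbut-2-en-1-yl)-2H-chromen-6-yl]prop-2-yn-1-one | C#CC(=O)c1c(OCOC)c(CC=C(C)C)c2OC(C)(C)C=Cc2c1OCOC
A8 | alternative 3 | furan | c1ccoc1
A9 | alternative 3 | [5,7-bis(methoxymethoxy)-2,2-dimethyl-8-(3-methylbut-2-en-1-yl)-2H-chromen-6-yl](7-oxabicyclo[2.2.1]hepta-2,5-dien-2-yl)methanone (racemic) | O=C(C1=CC2C=CC1O2)c1c(OCOC)c(CC=C(C)C)c2OC(C)(C)C=Cc2c1OCOC
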